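**Plan**
1. Ring labels: ring A is the catechol ring with C1–CH2, C3/C4–OH and C5–O(ring B); ring B is the para-phenylene; ring C is the catechol ring with C1–CH2, C2–O(ring D) and C3/C4–OH; ring D is the ortho-phenylene.
2. Cuts: first the O(ring D)–C2(ring C) bond of the 17-membered ring; then the aryl–CH2 bonds at C1 of ring C and at the ortho carbon of ring D; last the O–C(ring B) bond of the A–O–B ether.
3. Enabling feature: C2 of ring C is ortho to C3, which bears an oxygen in the target. That oxygen is carried as a nitro group, which makes C2–F an SNAr electrophile and is afterwards converted to the C3 hydroxyl.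
4. Forward order: A–O–B ether (SNAr), ring D joined (B-alkyl Suzuki–Miyaura), ring C joined (B-alkyl Suzuki–Miyaura), ring D phenol freed, 17-membered ring closed, NO2 → NH2 → OH, three methyl ethers cleaved.
5. Stereochemistry: the target has no stereocentre, so nothing has to be controlled.

Key step: step 9

Remark: the cyclophane is taken as conformationally mobile (no stable planar chirality); compounds 1, 3, 4 and 7 are taken as purchasable.

Step 1
Reactants: 1 1-fluoro-3-methoxy-2-nitrobenzene
Product: 2 1-bromo-2-fluoro-4-methoxy-3-nitrobenzene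
Conditions: NBS, TFA, H2SO4 (cat.), 40 °C
Reagents that add atoms: N-bromosuccinimide, O=C1CCC(=O)N1Br
Why: Electrophilic aromatic bromination, in which the methoxy group (the only activating substituent) directs to its para position, also ortho to fluorine and meta to nitro, so the 1,2,3,4-pattern of ring C should form with the ortho isomer as a minor product to be removed.

Step 2
Reactants: 3 3-hydroxy-4,5-dimethoxybenzaldehyde, 4 4-fluorobenzonitrile
Product: 5 4-(5-formyl-2,3-dimethoxyphenoxy)benzonitrile
Conditions: K2CO3, DMF, 120 °C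
Reagents that add atoms: none
Why: Intermolecular SNAr, in which the phenoxide of 3 displaces fluoride para to the nitrile of 4 while the aldehyde on the electron-rich ring is inert to carbonate.

Step 3
Reactants: 5 4-(5-formyl-2,3-dimethoxyphenoxy)benzonitrile
Product: 6 4-(5-ethenyl-2,3-dimethoxyphenoxy)benzonitrile
Conditions: Ph3PCH3Br, KOtBu, THF, 0 °C to rt
Reagents that add atoms: methyltriphenylphosphonium bromide, C[P+](c1ccccc1)(c1ccccc1)c1ccccc1.[Br-]
Why: Wittig methylenation, in which the non-stabilised ylide adds to the aldehyde far faster than to the nitrile, so only the formyl group becomes the vinyl group.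

Step 4
Reactants: 6 4-(5-ethenyl-2,3-dimethoxyphenoxy)benzonitrile, 7 1-bromo-2-(methoxymethoxy)benzene
Product: 9 4-[2,3-dimethoxy-5-[2-[2-(methoxymethoxy)phenyl]ethyl]phenoxy]benzonitrile, via alkylborane 8 (not isolated)
Conditions: 9-BBN-H, THF, 0 °C to rt; then 7, PdCl2(dppf) (5 mol %), K3PO4 (3 M aq.), DMF, 60 °C
Reagents that add atoms: none
Why: B-alkyl Suzuki–Miyaura coupling, in which 9-BBN-H adds anti-Markovnikov to the styrene and the primary alkylborate transfers the CH2CH2 unit to the arylpalladium bromide from 7, reductive elimination at the dppf complex outrunning beta-hydride elimination and the nitrile and MOM ether staying intact.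

Step 5
Reactants: 9 4-[2,3-dimethoxy-5-[2-[2-(methoxymethoxy)phenyl]ethyl]phenoxy]benzonitrile
Product: 11 4-[2,3-dimethoxy-5-[2-[2-(methoxymethoxy)phenyl]ethyl]phenoxy]benzaldehyde, via aluminated aldimine 10 (not isolated)
Conditions: iBu2AlH, toluene/CH2Cl2, −78 to −20 °C; then 1 M HCl, 0 °C
Reagents that add atoms: water, O
Why: Partial reduction of a nitrile with iBu2AlH, in which one hydride adds to give the N-aluminated aldimine that cold dilute acid hydrolyses to the aldehyde without loss of the MOM acetal.

Step 6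
Reactants: 11 4-[2,3-dimethoxy-5-[2-[2-(methoxymethoxy)phenyl]ethyl]phenoxy]benzaldehyde
Product: 12 1-(4-ethenylphenoxy)-2,3-dimethoxy-5-[2-[2-(methoxymethoxy)phenyl]ethyl]benzene
Conditions: Ph3PCH3Br, KOtBu, THF, 0 °C to rt
Reagents that add atoms: methyltriphenylphosphonium bromide, C[P+](c1ccccc1)(c1ccccc1)c1ccccc1.[Br-]
Why: Wittig methylenation of an aryl aldehyde as in step 3, all other groups being ethers that are inert to the ylide.

Step 7
Reactants: 12 1-(4-ethenylphenoxy)-2,3-dimethoxy-5-[2-[2-(methoxymethoxy)phenyl]ethyl]benzene, 2 1-bromo-2-fluoro-4-methoxy-3-nitrobenzene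
Product: 14 1-[2-[4-[2,3-dimethoxy-5-[2-[2-(methoxymethoxy)phenyl]ethyl]phenoxy]phenyl]ethyl]-2-fluoro-4-methoxy-3-nitrobenzene, via alkylborane 13 (not isolated)
Conditions: 9-BBN-H, THF, 0 °C to rt; then 2, PdCl2(dppf) (5 mol %), K3PO4 (3 M aq.), THF/DMF, rt to 40 °C
Reagents that add atoms: none
Why: B-alkyl Suzuki–Miyaura coupling as in step 4, in which zerovalent palladium inserts into the C–Br and not the C–F bond of 2 and the mild base at low temperature should spare the activated fluoride, giving the saturated bridge directly without a hydrogenation that would reduce the nitro group.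

Step 8
Reactants: 14 1-[2-[4-[2,3-dimethoxy-5-[2-[2-(methoxymethoxy)phenyl]ethyl]phenoxy]phenyl]ethyl]-2-fluoro-4-methoxy-3-nitrobenzene
Product: 15 2-[2-[3-[4-[2-(2-fluoro-4-methoxy-3-nitrophenyl)ethyl]phenoxy]-4,5-dimethoxyphenyl]ethyl]phenol
Conditions: HCl (3 M aq.), MeOH/THF, 50 °C
Reagents that add atoms: none
Why: Acid-catalysed acetal cleavage of the MOM ether, which frees the ring D phenol while the aryl methyl ethers, the diaryl ether and the fluoronitroarene are inert to dilute acid.

Step 9
Reactants: 15 2-[2-[3-[4-[2-(2-fluoro-4-methoxy-3-nitrophenyl)ethyl]phenoxy]-4,5-dimethoxyphenyl]ethyl]phenol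
Product: 16 macrocyclic nitro trimethyl ether (target skeleton with OMe at C3 and C4 of ring A and at C4 of ring C, and NO2 at C3 of ring C)
Conditions: K2CO3, DMF, 0.005 M (slow addition of 15), 60 °C
Reagents that add atoms: none
Why: Deprotonation gives the ring D phenoxide, which adds to C2 of ring C ipso to fluorine to form a Meisenheimer anion whose charge is taken up by the ortho nitro group at C3, and loss of fluoride restores the arene (intramolecular SNAr). The closest known reaction type is the nitro-activated SNAr cycloetherification that closes 14- to 17-membered diaryl ether cyclophanes of the isodityrosine class. The 17-membered ring is closed as a macrocyclization by ipso attack at a trigonal carbon (formally 17-exo-trig with respect to the C2=C3 bond), helped by the two flexible CH2CH2 bridges and kept ahead of oligomer formation by slow addition at high dilution. No stereocentre is formed, since the sp3 carbon of the Meisenheimer intermediate is transient. The step needs site selectivity (C2–F rather than the C4 methoxy or the nitro group) and O- rather than C-arylation of the phenoxide; fluoride ortho to nitro is by far the best leaving group in the molecule, and a potassium phenoxide in DMF should react at oxygen.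

Step 10
Reactants: 16 macrocyclic nitro trimethyl ether
Product: 17 macrocyclic aniline (as 16 with NH2 at C3 of ring C)
Conditions: H2 (1 atm), Pd/C (10 %), EtOAc/EtOH, rt
Reagents that add atoms: none
Why: Catalytic hydrogenation of an aromatic nitro group to the aniline, the macrocycle holding no alkene, benzyl ether or halogen and diaryl ethers being stable under these conditions.

Step 11
Reactants: 17 macrocyclic aniline
Product: 19 macrocyclic phenol (as 16 with OH at C3 of ring C), via diazonium hydrogen sulfate 18 (not isolated)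
Conditions: NaNO2, H2SO4, H2O/AcOH, 0 °C; then Cu(NO3)2 (large excess), Cu2O, H2O, rt
Reagents that add atoms: water, O
Why: Diazotization followed by Sandmeyer-type hydroxydediazoniation, in which monovalent copper reduces the diazonium ion to the aryl radical and divalent copper nitrate in large excess should capture it and deliver OH from bound water faster than the radical can attack ring D.

Step 12
Reactants: 19 macrocyclic phenol
Product: 20 target compound CNP0114693.0
Conditions: BBr3, CH2Cl2, −78 °C to rt; then H2O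
Reagents that add atoms: none
Why: Lewis-acid ether cleavage with BBr3, in which each complexed methoxy group loses its methyl to bromide by SN2 while the two diaryl ether bonds, having no sp3 carbon, survive, and hydrolysis of the aryl borates frees both catechols.

**Compound list**
1 | 1-fluoro-3-methoxy-2-nitrobenzene | COc1cccc(F)c1[N+](=O)[O-] | starting material
2 | 1-bromo-2-fluoro-4-methoxy-3-nitrobenzene | COc1ccc(Br)c(F)c1[N+](=O)[O-] | intermediate
3 | 3-hydroxy-4,5-dimethoxybenzaldehyde | COc1cc(C=O)cc(O)c1OC | starting material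
4 | 4-fluorobenzonitrile | N#Cc1ccc(F)cc1 | starting material
5 | 4-(5-formyl-2,3-dimethoxyphenoxy)benzonitrile | COc1cc(C=O)cc(Oc2ccc(C#N)cc2)c1OC | intermediate
6 | 4-(5-ethenyl-2,3-dimethoxyphenoxy)benzonitrile | COc1cc(C=C)cc(Oc2ccc(C#N)cc2)c1OC | intermediate
7 | 1-bromo-2-(methoxymethoxy)benzene | COCOc1ccccc1Br | starting material
8 | alkylborane: 4-[5-[2-(9-borabicyclo[3.3.1]nonan-9-yl)ethyl]-2,3-dimethoxyphenoxy]benzonitrile | COc1cc(CCB2C3CCCC2CCC3)cc(Oc2ccc(C#N)cc2)c1OC | intermediate
9 | 4-[2,3-dimethoxy-5-[2-[2-(methoxymethoxy)phenyl]ethyl]phenoxy]benzonitrile | COCOc1ccccc1CCc1cc(OC)c(OC)c(Oc2ccc(C#N)cc2)c1 | intermediate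
10 | aluminated aldimine: N-(diisobutylalumanyl)imine of aldehyde 11 | COCOc1ccccc1CCc1cc(OC)c(OC)c(Oc2ccc(C=N[Al](CC(C)C)CC(C)C)cc2)c1 | intermediate
11 | 4-[2,3-dimethoxy-5-[2-[2-(methoxymethoxy)phenyl]ethyl]phenoxy]benzaldehyde | COCOc1ccccc1CCc1cc(OC)c(OC)c(Oc2ccc(C=O)cc2)c1 | intermediate
12 | 1-(4-ethenylphenoxy)-2,3-dimethoxy-5-[2-[2-(methoxymethoxy)phenyl]ethyl]benzene | COCOc1ccccc1CCc1cc(OC)c(OC)c(Oc2ccc(C=C)cc2)c1 | intermediate
13 | alkylborane: 9-BBN adduct of 12 (boron on the terminal carbon of the former vinyl group) | COCOc1ccccc1CCc1cc(OC)c(OC)c(Oc2ccc(CCB3C4CCCC3CCC4)cc2)c1 | intermediate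
14 | 1-[2-[4-[2,3-dimethoxy-5-[2-[2-(methoxymethoxy)phenyl]ethyl]phenoxy]phenyl]ethyl]-2-fluoro-4-methoxy-3-nitrobenzene | COCOc1ccccc1CCc1cc(OC)c(OC)c(Oc2ccc(CCc3ccc(OC)c([N+](=O)[O-])c3F)cc2)c1 | intermediate
15 | 2-[2-[3-[4-[2-(2-fluoro-4-methoxy-3-nitrophenyl)ethyl]phenoxy]-4,5-dimethoxyphenyl]ethyl]phenol | Oc1ccccc1CCc1cc(OC)c(OC)c(Oc2ccc(CCc3ccc(OC)c([N+](=O)[O-])c3F)cc2)c1 | intermediate
16 | macrocyclic nitro trimethyl ether (ring A 3,4-di-OMe; ring C 4-OMe, 3-NO2) | COc1cc2cc(c1OC)Oc1ccc(cc1)CCc1ccc(OC)c([N+](=O)[O-])c1Oc1ccccc1CC2 | intermediate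
17 | macrocyclic aniline (ring C 3-NH2) | COc1cc2cc(c1OC)Oc1ccc(cc1)CCc1ccc(OC)c(N)c1Oc1ccccc1CC2 | intermediate
18 | diazonium hydrogen sulfate of 17 | COc1cc2cc(c1OC)Oc1ccc(cc1)CCc1ccc(OC)c([N+]#N)c1Oc1ccccc1CC2.OS(=O)(=O)[O-] | intermediate
19 | macrocyclic phenol (ring C 3-OH, 4-OMe; ring A 3,4-di-OMe) | COc1cc2cc(c1OC)Oc1ccc(cc1)CCc1ccc(OC)c(O)c1Oc1ccccc1CC2 | intermediate
20 | CNP0114693.0 | Oc1cc2cc(c1O)Oc1ccc(cc1)CCc1ccc(O)c(O)c1Oc1ccccc1CC2 | target

**Step count and risks**
Total: 12 steps. Longest linear sequence: 11 steps (3 to 20, steps 2–12); step 1 is a one-step branch that enters at step 7.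

Step 9 (ring closure). The 17-membered closure may be slow because of strain in the transition state and lose to intermolecular etherification, which gives oligomers. The fallback makes the ether bond between two molecules and closes the ring at the C1(ring C)–CH2 bond instead. It sets out from styrene 12. The MOM group is removed with ZnBr2 and n-PrSH in CH2Cl2, which spares the vinyl group, to give 2-[2-[3-(4-ethenylphenoxy)-4,5-dimethoxyphenyl]ethyl]phenol F1. Intermolecular SNAr with bromide 2 (K2CO3, DMF, 50 °C) should give 1-bromo-2-[2-[2-[3-(4-ethenylphenoxy)-4,5-dimethoxyphenyl]ethyl]phenoxy]-4-methoxy-3-nitrobenzene F2. Hydroboration with 9-BBN-H gives the 9-BBN adduct of this bromo diaryl ether F3. An intramolecular B-alkyl Suzuki–Miyaura coupling at high dilution (PdCl2(dppf), AsPh3, Cs2CO3, DMF/THF/H2O) then closes the ring and comes back to the route at 16.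

Step 11 (NH2 to OH). The aryl radical may close onto ring D (Pschorr-type dibenzofuran formation) or abstract hydrogen, and the diazonium ion may undergo azo coupling. The fallback avoids the diazonium ion by carrying the C3 oxygen as a formyl group, which also activates C2–F and is excised by Baeyer–Villiger (Dakin-type) oxidation. It sets out from styrene 12 as its 9-BBN adduct 13. Coupling under the conditions of step 7 with 3-bromo-2-fluoro-6-methoxybenzaldehyde F4 (from 2-fluoro-6-methoxybenzaldehyde and NBS) should give 3-[2-[4-[2,3-dimethoxy-5-[2-[2-(methoxymethoxy)phenyl]ethyl]phenoxy]phenyl]ethyl]-2-fluoro-6-methoxybenzaldehyde F5. HCl in MeOH gives 2-fluoro-3-[2-[4-[5-[2-(2-hydroxyphenyl)ethyl]-2,3-dimethoxyphenoxy]phenyl]ethyl]-6-methoxybenzaldehyde F6. Cs2CO3 in DMF at 100 °C and high dilution closes the ring by SNAr ortho to the formyl group to give the macrocyclic aldehyde (16 with CHO in place of NO2) F7. mCPBA in CH2Cl2 gives the macrocyclic aryl formate (19 with OCHO in place of the C3 hydroxyl) F8, and K2CO3 in MeOH cleaves it, which comes back to the route at 19.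

Step 7 (second bridge). The aqueous base may hydrolyse the activated C–F bond, and beta-hydride elimination or protodeboronation may consume the alkylborane. The fallback works without water. It sets out from styrene 12 and bromide 2. A Heck reaction (Pd(OAc)2, P(o-tol)3, Et3N, DMF, 90 °C) should give the (E)-stilbene (14 with CH=CH between rings B and C) F9. Diimide reduction (2-nitrobenzenesulfonyl hydrazide, Et3N, CH2Cl2, rt) saturates the alkene, leaves the nitro group and the fluoride, and comes back to the route at 14.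

**Further compounds**
F1 | step 9 | 2-[2-[3-(4-ethenylphenoxy)-4,5-dimethoxyphenyl]ethyl]phenol | Oc1ccccc1CCc1cc(OC)c(OC)c(Oc2ccc(C=C)cc2)c1
F2 | step 9 | 1-bromo-2-[2-[2-[3-(4-ethenylphenoxy)-4,5-dimethoxyphenyl]ethyl]phenoxy]-4-methoxy-3-nitrobenzene | COc1ccc(Br)c(Oc2ccccc2CCc2cc(OC)c(OC)c(Oc3ccc(C=C)cc3)c2)c1[N+](=O)[O-]
F3 | step 9 | 9-BBN adduct of F2 (boron on the terminal carbon of the former vinyl group) | COc1ccc(Br)c(Oc2ccccc2CCc2cc(OC)c(OC)c(Oc3ccc(CCB4C5CCCC4CCC5)cc3)c2)c1[N+](=O)[O-]
F4 | step 11 | 3-bromo-2-fluoro-6-methoxybenzaldehyde | COc1ccc(Br)c(F)c1C=O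
F5 | step 11 | 3-[2-[4-[2,3-dimethoxy-5-[2-[2-(methoxymethoxy)phenyl]ethyl]phenoxy]phenyl]ethyl]-2-fluoro-6-methoxybenzaldehyde | COCOc1ccccc1CCc1cc(OC)c(OC)c(Oc2ccc(CCc3ccc(OC)c(C=O)c3F)cc2)c1
F6 | step 11 | 2-fluoro-3-[2-[4-[5-[2-(2-hydroxyphenyl)ethyl]-2,3-dimethoxyphenoxy]phenyl]ethyl]-6-methoxybenzaldehyde | Oc1ccccc1CCc1cc(OC)c(OC)c(Oc2ccc(CCc3ccc(OC)c(C=O)c3F)cc2)c1
F7 | step 11 | macrocyclic aldehyde (16 with CHO in place of NO2) | COc1cc2cc(c1OC)Oc1ccc(cc1)CCc1ccc(OC)c(C=O)c1Oc1ccccc1CC2
F8 | step 11 | macrocyclic aryl formate (19 with OCHO in place of the C3 hydroxyl) | COc1cc2cc(c1OC)Oc1ccc(cc1)CCc1ccc(OC)c(OC=O)c1Oc1ccccc1CC2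
F9 | step 7 | (E)-stilbene analogue of 14 | COCOc1ccccc1CCc1cc(OC)c(OC)c(Oc2ccc(/C=C/c3ccc(OC)c([N+](=O)[O-])c3F)cc2)c1
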